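## Retrosynthetic overview

1. Last bond cut: C4–C1′. Acid ionisation of cis-2-methylchroman-4,5-diol gives an ortho-quinone methide (C4=C4a–C5=O). 1,8-Dimethoxynaphthalene adds to it para to a methoxy group and trans to the C2 methyl group, which sets C4.
2. The diol comes from (R)-5-hydroxy-2-methylchroman-4-one. Its pyran ring is cut at O1–C8a, and its benzene ring is taken back to a non-aromatic 5-hydroxycyclohexane-1,3-dione ring.
3. Enabling feature: in the benzene ring of the chroman, C4a is flanked by two oxygen-bearing carbons (C8a–O1 and C5–OH) and C7 is unsubstituted. The ring is therefore a 2-acylresorcinol, that is, a twice dehydrated 2-acyl-5-hydroxycyclohexane-1,3-dione; at that level C8a is a ketone carbon delta to the C2 hydroxyl, and the two ring carbonyls are interchangeable.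
4. The triketone comes from C-acylation of silylated dihydrophloroglucinol (one hydrogenation from phloroglucinol) with (R)-3-silyloxybutanoic acid, which is chiral pool and sets C2.
5. Ring order: the carbocycle is bought aromatic and de-aromatised; the pyran ring is then closed and the carbocycle re-aromatised in one operation; the naphthalene is attached last.

Key step: step 6

Assumption: 1,3-dicarbonyl compounds are drawn as keto tautomers and chroman numbering is used for all precursors. The ring carbinol carbon (later C7) carries no stereodescriptor, because it is not a fixed stereocentre in 2, 4, 9 and 10 and is erased in step 6.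

## Route

Step 1
Reactants: 1 phloroglucinol
Product: 2 dihydrophloroglucinol (5-hydroxycyclohexane-1,3-dione)
Conditions: H2 (3.5 bar), Rh/Al2O3, NaOH (1 equiv), H2O, 23 °C; then HCl to pH 3, 0 °C
Reagents that add atoms: none
Why: This is partial hydrogenation of a polyphenolate, the reaction type that turns resorcinol into cyclohexane-1,3-dione; the monoanion takes up one H2 through its keto tautomer, and the product persists as the reduction-resistant vinylogous carboxylate until it is acidified in the cold.

Step 2
Reactants: 2 dihydrophloroglucinol
Product: 4 5-(tert-butyldimethylsilyloxy)cyclohexane-1,3-dione, via bis-silyl enone 3 (not isolated)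
Conditions: TBSCl (2.2 equiv), imidazole (4.5 equiv), DMF, 0 to 23 °C; then aq citric acid, THF, 23 °C
Reagents that add atoms: tert-butyldimethylsilyl chloride, CC(C)(C)[Si](C)(C)Cl
Why: Standard silyl ether formation caps the enol and the secondary alcohol, and the mild acid wash hydrolyses only the vinylogous silyl ester of 3, so the ring carbinol alone stays protected, which blocks its acylation in step 5 and makes the dione soluble in CH2Cl2.

Step 3
Reactants: 5 methyl (R)-3-hydroxybutanoate
Product: 6 methyl (R)-3-(tert-butyldimethylsilyloxy)butanoate
Conditions: TBSCl, imidazole, DMF, 23 °C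
Reagents that add atoms: tert-butyldimethylsilyl chloride, CC(C)(C)[Si](C)(C)Cl
Why: This is silyl ether formation at the only hydroxyl group, and the stereocentre (future C2, R) comes from the chiral pool and is not touched.

Step 4
Reactants: 6 methyl (R)-3-(tert-butyldimethylsilyloxy)butanoate
Product: 7 (R)-3-(tert-butyldimethylsilyloxy)butanoic acid
Conditions: LiOH, THF/MeOH/H2O, 23 °C; then HCl to pH 3, 0 °C
Reagents that add atoms: lithium hydroxide, [Li+].[OH-]
Why: This is ester saponification, in which the secondary silyl ether survives and the silyloxy group is too poor a leaving group for beta-elimination, so the stereocentre is preserved.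

Step 5
Reactants: 4 5-(tert-butyldimethylsilyloxy)cyclohexane-1,3-dione; 7 (R)-3-(tert-butyldimethylsilyloxy)butanoic acid
Product: 9 (R)-2-[3-(tert-butyldimethylsilyloxy)butanoyl]-5-(tert-butyldimethylsilyloxy)cyclohexane-1,3-dione, via enol ester 8 (not isolated)
Conditions: DCC, DMAP (1.2 equiv), CH2Cl2, 0 to 23 °C; aq citric acid wash
Reagents that add atoms: none
Why: Steglich-type acylation gives the enol ester 8, and DMAP then relays the acyl group from oxygen to C2 of the dione (O-to-C acyl migration, the standard route to 2-acylcyclohexane-1,3-diones), driven by the strongly hydrogen-bonded beta-triketone enol.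

Step 6
Reactants: 9 (R)-2-[3-(tert-butyldimethylsilyloxy)butanoyl]-5-(tert-butyldimethylsilyloxy)cyclohexane-1,3-dione
Product: 12 (R)-5-hydroxy-2-methylchroman-4-one, via desilylated triketone 10 (not isolated), via bicyclic hydroxy enedione 11 (not isolated)
Conditions: TsOH·H2O (2.5 equiv), MeCN, 23 °C; then 75 °C
Reagents that add atoms: none
Why: The acid first hydrolyses both silyl ethers to 10, whose C2 hydroxyl sits delta to the ring carbonyl carbon C8a inside a delta-hydroxy-beta-dicarbonyl array; it adds to that carbonyl and the hemiketal loses water to give the vinylogous ester 11, the closest known reaction type being the acid-catalysed cyclodehydration of delta-hydroxy-1,3-diketones to 2,3-dihydro-4H-pyran-4-ones. On warming, 11 enolises towards C8, the now allylic C7 hydroxyl leaves as water with the push of O1 and of the C5 oxygen, and the resulting cation is the C6-protonated arene, which loses a proton to give the phenol 12; the precedent is the acid-catalysed dehydration of dihydrophloroglucinol to resorcinol. The pyran ring closes in the 6-exo-trig mode at the C8a carbonyl, while the carbocycle is already present and only becomes aromatic, without any oxidant, so that the C2–C3 bond cannot be dehydrogenated to a chromone. No stereocentre is created: C2 stays R because its C–O bond is never broken, and the undefined C7 centre disappears. Two selectivities matter: closure must come before aromatisation, because a phenolic C8a can no longer be attacked by an alcohol, and this is secured by running the fast hemiketalisation at 23 °C before the slower loss of the C7 hydroxyl is switched on at 75 °C; and no choice between the two ring carbonyls is needed, because they flank C4a symmetrically and both closures give 12 once C7 is flat. Elimination of the C2 oxygen is held back because the triketone is enolised towards C4a and not towards C3.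

Step 7
Reactants: 12 (R)-5-hydroxy-2-methylchroman-4-one
Product: 13 (2R,4S)-2-methylchroman-4,5-diol (cis)
Conditions: NaBH4, THF/MeOH, −20 to 0 °C; aq NH4Cl
Reagents that add atoms: none
Why: In this borohydride reduction of a chromanone, axial hydride delivery to the half-chair with an equatorial C2 methyl group should give mainly the cis (4S) pseudo-equatorial alcohol, the low temperature holds back loss of the C4 oxygen, and the C4 configuration is of no consequence because step 8 passes through a planar C4.

Step 8
Reactants: 13 (2R,4S)-2-methylchroman-4,5-diol; 14 1,8-dimethoxynaphthalene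
Product: 16 cladonaphchrom A, (2R,4S)-4-(4,5-dimethoxynaphthalen-1-yl)-2-methylchroman-5-ol (trans), via ortho-quinone methide 15 (not isolated)
Conditions: 14 (3 equiv), TsOH·H2O (10 mol %), (CF3)2CHOH/CH2Cl2, 0 °C, slow addition of 13
Reagents that add atoms: none
Why: In this Friedel–Crafts alkylation by a benzylic alcohol of the flavan-4-ol type, acid expels the C4 hydroxyl with the push of the C5 hydroxyl and O1 to give 15 (protonated form: the 2,6-dioxygenated benzylic cation), 14 attacks through its most nucleophilic and least hindered position para to a methoxy group, and axial approach to the half-chair that holds the C2 methyl group equatorial places the naphthyl group pseudo-axial and trans to the methyl group (4S), which is also the arrangement that avoids peri strain with the C5 hydroxyl.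

## Compound list

1 | phloroglucinol (benzene-1,3,5-triol) | Oc1cc(O)cc(O)c1 | starting material
2 | dihydrophloroglucinol (5-hydroxycyclohexane-1,3-dione) | O=C1CC(O)CC(=O)C1 | intermediate
3 | 3,5-bis(tert-butyldimethylsilyloxy)cyclohex-2-en-1-one (racemic, not isolated) | O=C1C=C(O[Si](C)(C)C(C)(C)C)CC(O[Si](C)(C)C(C)(C)C)C1 | intermediate
4 | 5-(tert-butyldimethylsilyloxy)cyclohexane-1,3-dione | O=C1CC(O[Si](C)(C)C(C)(C)C)CC(=O)C1 | intermediate
5 | methyl (R)-3-hydroxybutanoate | C[C@@H](O)CC(=O)OC | starting material
6 | methyl (R)-3-(tert-butyldimethylsilyloxy)butanoate | C[C@@H](O[Si](C)(C)C(C)(C)C)CC(=O)OC | intermediate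
7 | (R)-3-(tert-butyldimethylsilyloxy)butanoic acid | C[C@@H](O[Si](C)(C)C(C)(C)C)CC(=O)O | intermediate
8 | 5-(tert-butyldimethylsilyloxy)-3-oxocyclohex-1-en-1-yl (R)-3-(tert-butyldimethylsilyloxy)butanoate (not isolated) | C[C@@H](O[Si](C)(C)C(C)(C)C)CC(=O)OC1=CC(=O)CC(O[Si](C)(C)C(C)(C)C)C1 | intermediate
9 | (R)-2-[3-(tert-butyldimethylsilyloxy)butanoyl]-5-(tert-butyldimethylsilyloxy)cyclohexane-1,3-dione | C[C@@H](O[Si](C)(C)C(C)(C)C)CC(=O)C1C(=O)CC(O[Si](C)(C)C(C)(C)C)CC1=O | intermediate
10 | 5-hydroxy-2-[(R)-3-hydroxybutanoyl]cyclohexane-1,3-dione (not isolated) | C[C@@H](O)CC(=O)C1C(=O)CC(O)CC1=O | intermediate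
11 | (2R)-7-hydroxy-2-methyl-2,3,7,8-tetrahydro-4H-chromene-4,5(6H)-dione (both C7 epimers, not isolated) | C[C@@H]1CC(=O)C2=C(CC(O)CC2=O)O1 | intermediate
12 | (R)-5-hydroxy-2-methylchroman-4-one | C[C@@H]1CC(=O)c2c(O)cccc2O1 | intermediate
13 | (2R,4S)-2-methylchroman-4,5-diol (cis) | C[C@@H]1C[C@H](O)c2c(O)cccc2O1 | intermediate
14 | 1,8-dimethoxynaphthalene | COc1cccc2cccc(OC)c12 | starting material
15 | (2R)-2-methyl-2,3-dihydro-5H-chromen-5-one (ortho-quinone methide, not isolated) | C[C@@H]1CC=C2C(=O)C=CC=C2O1 | intermediate
16 | cladonaphchrom A, (2R,4S)-4-(4,5-dimethoxynaphthalen-1-yl)-2-methylchroman-5-ol | COc1cccc2c([C@@H]3C[C@@H](C)Oc4cccc(O)c43)ccc(OC)c12 | target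

## Step count and risks

Total step count: 8. Longest linear sequence: 6 (steps 3, 4, 5, 6, 7, 8; the branch 1, 2, 5, 6, 7, 8 is equally long).

**First risk, step 6.**
- What may go wrong: the carbocycle may aromatise before the C2 hydroxyl has closed onto C8a. The acyl chain may be lost by retro-Claisen hydrolysis. The C2 oxygen may be eliminated and added back, which would erode the enantiomeric purity.
- Fallback: the same O1–C8a bond is made on a finished arene by intramolecular nucleophilic aromatic substitution. It sets out from 7 and comes back at 12.
- Coupling of 7 with N,O-dimethylhydroxylamine (EDC·HCl, N-methylmorpholine, CH2Cl2) gives the Weinreb amide F1.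
- Commercial 3-fluoroanisole is lithiated between its two substituents (n-BuLi, THF, −78 °C) to 2-fluoro-6-methoxyphenyllithium F2, which adds to F1 to give the silyloxy aryl ketone F3.
- Buffered fluoride (Bu4NF, AcOH, THF) frees the hydroxy ketone F4.
- K2CO3 in DMF closes the ring by displacement of the fluoride activated by the ortho ketone, giving (R)-5-methoxy-2-methylchroman-4-one F5.
- BCl3 (CH2Cl2, −78 to 0 °C) cleaves the methyl ether next to the carbonyl group by chelation and delivers 12.

**Second risk, step 8.**
- What may go wrong: the cation may be captured by the electron-rich benzene ring of a second molecule of 13 or of the product (oligomerisation). It may lose a proton to the chromene. It may also be attacked with poor facial or positional selectivity.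
- Fallback: a preformed aryl-metal nucleophile is used, and 15 is generated under basic instead of acidic conditions. It sets out from 13 and 14 and comes back at 16.
- Boc2O with a catalytic amount of DMAP converts 13 into the phenyl tert-butyl carbonate F6.
- NBS in MeCN brominates 14 para to a methoxy group to give 1-bromo-4,5-dimethoxynaphthalene F7, and magnesium in THF turns it into the Grignard reagent F8.
- An excess of F8 is added to F6 (THF, −78 to 0 °C). The C4 alkoxide takes over the carbonate group from the neighbouring phenol oxygen, the phenoxide expels tert-butyl carbonate to give 15, and F8 adds 1,4 at C4 along the axial trajectory trans to the methyl group to give 16.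

**Third risk, step 5.**
- What may go wrong: the ring silyloxy group, which is beta to the ketone of the enol ester 8, may be eliminated by the amine base, so that the ring aromatises to a resorcinol ester before the acyl group has reached carbon. The O-to-C migration may also stall.
- Fallback: the C7 oxygen is given up and the arene is made by oxidation instead of dehydration. It sets out from 7 and comes back at 12.
- DCC/DMAP acylation of commercial cyclohexane-1,3-dione, the classical substrate of this reaction, gives the triketone F9.
- TsOH·H2O in MeCN removes the silyl group and closes the O1–C8a bond to give the bicyclic enedione F10.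
- Wohl–Ziegler bromination (NBS, AIBN, PhCF3, reflux) at the allylic C8 position gives the bromide F11.
- Et3N removes HBr, and the dienone tautomerises to 12.

## Further compounds

F1 | step 6 | (R)-3-(tert-butyldimethylsilyloxy)-N-methoxy-N-methylbutanamide | C[C@@H](O[Si](C)(C)C(C)(C)C)CC(=O)N(C)OC
F2 | step 6 | 2-fluoro-6-methoxyphenyllithium | [Li]c1c(F)cccc1OC
F3 | step 6 | (R)-3-(tert-butyldimethylsilyloxy)-1-(2-fluoro-6-methoxyphenyl)butan-1-one | C[C@@H](O[Si](C)(C)C(C)(C)C)CC(=O)c1c(F)cccc1OC
F4 | step 6 | (R)-1-(2-fluoro-6-methoxyphenyl)-3-hydroxybutan-1-one | C[C@@H](O)CC(=O)c1c(F)cccc1OC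
F5 | step 6 | (R)-5-methoxy-2-methylchroman-4-one | C[C@@H]1CC(=O)c2c(OC)cccc2O1
F6 | step 8 | tert-butyl (2R,4S)-4-hydroxy-2-methylchroman-5-yl carbonate | C[C@@H]1C[C@H](O)c2c(OC(=O)OC(C)(C)C)cccc2O1
F7 | step 8 | 1-bromo-4,5-dimethoxynaphthalene | COc1cccc2c(Br)ccc(OC)c12
F8 | step 8 | (4,5-dimethoxynaphthalen-1-yl)magnesium bromide | COc1cccc2c([Mg]Br)ccc(OC)c12
F9 | step 5 | (R)-2-[3-(tert-butyldimethylsilyloxy)butanoyl]cyclohexane-1,3-dione | C[C@@H](O[Si](C)(C)C(C)(C)C)CC(=O)C1C(=O)CCCC1=O
F10 | step 5 | (R)-2-methyl-2,3,7,8-tetrahydro-4H-chromene-4,5(6H)-dione | C[C@@H]1CC(=O)C2=C(CCCC2=O)O1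
F11 | step 5 | (2R)-8-bromo-2-methyl-2,3,7,8-tetrahydro-4H-chromene-4,5(6H)-dione | C[C@@H]1CC(=O)C2=C(C(Br)CCC2=O)O1
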